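If you follow one substrate molecule to a fork where the path to target needs free catalyst and another path does not, the odds for target rise in step with c(free catalyst).

| flask | substrate | gas phase | free catalyst | remark | time |
|---|---|---|---|---|---|
| north-east | 0.20 M | 10 mM (held) | 2.7 mM | run made earlier |  |
| south-west | 0.20 M | 10 mM (held) | 6 mM | run made earlier |  |
| flask | 0.20 M | 10 mM (held) | 4.0 mM |  | 1.0 h |

| run | time / min | target / % |
|---|---|---|
| north-east | 5.00 | 5.7 |
| north-east | 10.0 | 7.5 |
| north-east | 15.0 | 10.6 |
| north-east | 30.0 | 10.0 |
| north-east | 60.0 | 9.2 |
| south-west | 12.0 | 18.4 |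
| south-west | 25.0 | 18.4 |
| south-west | 40.0 | 19.3 |
| south-west | 50.0 | 17.2 |
| south-west | 60.0 | 18.8 |

(readings scatter by 1 percentage point)
- amount of target at 1.0 h, in percent of the substrate charged
- concentration of dissolved gas in solution at 1.0 h, in percent of saturation

My own reckoning reads each plateau as such a split of the whole substrate, which the readings cannot confirm because they do not show substrate. The north-east plateau averages 9.93% and the south-west one 18.4%. Target over the rest, divided by the charged c(free catalyst), gives 0.0408 mM⁻¹ and 0.0376 mM⁻¹, so I carry their mean, the whole-run odds per unit of catalyst charged, 0.0392 mM⁻¹. For the flask this gives 13.6%.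

The forecast, on different grounds, says 13.4% of target and 99% of saturation, holding that “The plateau scales roughly with catalyst charge”.

The flask gives 13.2% and >99.9%.

    2 substrate → self-condensation product (k = 1.60 × 10⁻⁵ L mol⁻¹ s⁻¹)
    gas phase ⇌ dissolved gas, rate k2*(csat - [dissolved gas]) (kL = 0.0930 s⁻¹)
    free catalyst → spent catalyst (k = 0.00280 s⁻¹)
    substrate + dissolved gas → uncatalysed product (k = 0.210 L mol⁻¹ s⁻¹)
    substrate + dissolved gas + free catalyst → free catalyst + target (k = 22.0 L² mol⁻² s⁻¹)

At 1.00 h the flask holds 0.0660% of its substrate, with 13.2% as target and 86.6% as uncatalysed product, so the fork is real, and the flask's whole-run odds per unit of catalyst charged come to 0.0379 mM⁻¹. Removing the conversion of free catalyst into spent catalyst lifts the flask's target from 13.2% to 29.5%, which is 19% of what is missing, so this step is a part of the reason. For the neighbour charged with 16.0 mM of free catalyst, proportion to the charge from this flask gives 52.6%, the odds give 38.5%, and the neighbour gives 39.6%.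

The runs stem from a simulated flask with made-up constants, and the scatter is random.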